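The readings were generated by integration on assumed constants.

The ratio to watch in this flask is target formed per partner charged.

- amber: starting material 0.010 M (fed, over 40 min); partner 9 mM; capture agent 0.10 mM; run made earlier; the fed solution adds 0.50 times the starting volume
- flask: starting material 0.010 M (fed, over 40 min); partner 9.00 mM; capture agent 0.200 mM; time 30 h; the fed solution adds 0.50 times the starting volume

amber run (percent of the starting material charged)

| time / h | starting material / % | target / % | intermediate A / % |
|---|---|---|---|
| 0.250 | 26.6 | 1.5 | 5.9 |
| 0.833 | 22.6 | 3.4 | 45.1 |
| 1.33 | 5.1 | 4.8 | 65.7 |
| 2.00 | 1.6 | 4.0 | 68.1 |
| 3.00 | 1.3 | 3.8 | 61.1 |

(standard deviation of a reading: 1 percentage point)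

- charges are per starting volume, the dose included; the dosed solution carries all of it
- the reaction counts as stopped when no species that holds the starting material changes by six tenths of a point or more over the second half of the time
- percentages count the whole charge, also what has not yet gone in
- no earlier run changes the charge of capture agent; that part of a forecast is a guess
- a reading of intermediate A is of its free form alone

- at 30 h, what has stopped the reaction, if anything has (forward and back rates have come level / all of the starting material has reacted / it is still moving)
- conversion of starting material at 30 h
- amount of target at 30 h, in percent of the starting material charged
- amount of intermediate A at 30 h, in percent of the starting material charged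

I go up the time scales in the amber run. The feed lasts 40 min. After it, starting material falls from 22.6% to 5.1% between 0.833 h and 1.33 h, a half-life read at 0.231 h. Its last reading, 1.3%, stands near the scatter of 1 percentage point. I expect no starting material at 30 h in the flask, because that half-life is short against the time.

Target in the amber run reaches 4.8% by 1.33 h and then stays level within scatter, so I replace its late curve by its mean, 4.20%. The error is small: the farthest reading lies 0.6 points from the mean, less than the scatter. The yield on partner, the share of charged partner that ends as target, is then 4.67%. The flask repeats the amber charges of starting material and partner with twice the capture agent, whose effect I can only guess, so I commit to 4.20% target.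

The slowest rung is intermediate A, whose last two readings in the amber run fall at a pace that reads as a half-life of about 6.39 h, longer than the feed and the fall of starting material, while 33.8% of the charge is unseen at 3.00 h. Those readings do not show where it stops, so I give no figure for it and no verdict on whether the flask has stopped.

The forecast says it is still moving, with conversion 99%, target 4% and intermediate A 6%, and on target it reads “Target stays flat”.

The flask gives: all of the starting material has reacted, conversion 100%, target 4.55% and intermediate A 48.9%, with intermediate C at 46.5% beside it.

    capture agent + intermediate B → trapped intermediate (k = 0.00540 M⁻¹ s⁻¹)
    starting material + partner → target (k = 0.0150 M⁻¹ s⁻¹)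
    intermediate A ⇌ intermediate C (K = 0.950, k = 8.80 × 10⁻⁵ s⁻¹)
    starting material → intermediate B (k = 4.90 × 10⁻⁴ s⁻¹)
    starting material → intermediate A (k = 4.00 × 10⁻⁴ s⁻¹)
    partner → decomposed reagent (k = 4.20 × 10⁻⁴ s⁻¹)
    intermediate B → intermediate A (k = 5.50 × 10⁻⁴ s⁻¹)

In this flask the yield on partner comes to 5.06%, against the 4.67% I carried from the amber run. A neighbouring flask differs in one setting: it holds 0.036 M of partner, which is 3.60 equiv on starting material. The same yield on partner gives me 16.8% target for that neighbouring flask. It gives 16.4%, and its yield on partner is 4.55%.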